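All runs were computed for substances that don't exist; noise was put on by code.

L was the species I had to follow in this flask: the proposed steps make it from G and spend it on J, which comes from Z, while pairs of J can leave as Q.

| setting | theta | delta | epsilon | flask |
|---|---|---|---|---|
| G | 0.30 M | 0.30 M | 0.45 M | 0.30 M |
| Z | 0.47 equiv | 1.9 equiv | 0.95 equiv | 0.950 equiv |
| remark | run made earlier | run made earlier | run made earlier |  |
| time |  |  |  | 40 min |

| run | time / min | L / % | X / % |
|---|---|---|---|
| theta | 1.33 | 28.2 | 1.6 |
| theta | 4.00 | 56.3 | 7.8 |
| theta | 10.0 | 62.7 | 28.3 |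
| theta | 30.0 | 53.1 | 45.5 |
| delta | 1.33 | 25.6 | 2.8 |
| delta | 4.00 | 35.4 | 27.1 |
| delta | 10.0 | 17.6 | 76.0 |
| delta | 30.0 | 0 | 100.1 |
| epsilon | 1.33 | 26.0 | 2.6 |
| epsilon | 4.00 | 41.2 | 18.8 |
| epsilon | 10.0 | 32.8 | 57.4 |
| epsilon | 30.0 | 12.9 | 87.8 |

(standard deviation of a reading: 1 percentage point)

- time up to 40 min at which L stands highest
- the amount of L, in percent of the G charged, at that time
- the first time at which L reaches 15%, in the same percent, in min

I reckoned with two extreme versions. In the slow one, J left L alone, so L was simply the G lost, first order. From L plus X in the theta run at 4.00 min I read a constant of 0.256 min⁻¹, which put L at 15% after 0.635 min, earlier than the forecast's time.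

In the fast one, each J took an L the moment it formed. Z, the limiting reagent here, then ended by leaving L the free share, one minus the equivalents of Z, which for this flask was 5.00% of the G charged. The theta charge gives 53.0%, and its L read 53.1% at 30.0 min. The epsilon run, with the same equivalents as this flask, still read 12.9% at 30.0 min, above its free share, so that run had not come down to the end of the fast version.

This flask has a smaller c(G) than epsilon and more Z than theta. I therefore placed its peak between epsilon's reading of 41.2% and theta's of 62.7%. The forecast said 48.5% at 4.8 min, “where formation and consumption balance”, and 15% by 0.66 min.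

The flask gave 48.4% at 4.95 min, and L reached 15% at 0.669 min.

    L + J → X (k = 0.0230 L mol⁻¹ s⁻¹)
    Z → J (k = 0.00330 s⁻¹)
    2 J → Q (k = 6.90 × 10⁻⁴ L mol⁻¹ s⁻¹)
    G → L (k = 0.00410 s⁻¹)

At 400 min this flask held 0% of its Z and 8.64% of L, with c(Q) at 0.00546 M. That L is the free share 5.00% plus the J that paired into Q, worth 3.64% of the G charge. The neighbour charged with 0.240 equiv of Z has a free share of 76.0%, and it held 76.1% of L at 40.0 min.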